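## Structural features

The target is a biflavonoid in which a (2S)-flavanone (naringenin: benzo ring A, dihydropyranone ring C, 4-hydroxyphenyl ring B) is joined through C6 of its ring A to C8'' of a flavone (apigenin) by one aryl–aryl bond. C2 is the only stereocentre and no other stereocentre stands next to it, so it has to be set by a chiral reagent or catalyst. The C6–C8'' bond is flanked by four oxygen-bearing ortho carbons (C5, C7, C7'' and C8a''). This makes it hard to form and turns it into a hindered axis whose configuration the target structure leaves open. The fragile points are C2 (lost when base or heat opens ring C to the 2'-hydroxychalcone and it recloses), the six free phenols, and the flavone enone and aryl ketone, which limit reductive conditions. The real difficulty is regiochemical as much as stereochemical: the link must sit at C6 and not C8 of the flavanone and at C8'' and not C6'' of the flavone, and the two oxygens ortho to the C4 acyl group must be told apart, one becoming O1 and the other the C5 phenol. The key step uses the fact that C2 is a benzylic ether carbon on O1 and C3 is a methylene next to the C4 ketone. A ketocarbene at C3 can insert into the benzylic C–H of an aryl 4-oxybenzyl ether on O1, which forms C2–C3, closes ring C, fixes which oxygen becomes O1 and sets C2 in one operation.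

## Logic of the disconnections

16 to 15: the five phenolic O–benzyl bonds are cut. Hydrogenolysis is neutral, so the base-sensitive C2 centre is not endangered, and the polyphenol is released in the last step with only filtration as work-up. The forward step must cleave benzyl ethers faster than it reduces the flavone C2''=C3'' bond, the C4 ketone or the benzylic C2–O1 bond.

15 to 14: the O–Si bond at the C5 oxygen is cut. This oxygen needs a group of its own because it must carry no activated C–H during the key step. The forward step must be buffered so that no phenoxide or enolate opens ring C.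

14 to 13: the C2–C3 bond is cut, which opens ring C and removes the stereocentre. This reduces the flavanone to an aryl diazomethyl ketone with an O-benzyl-type ether, and the ether position alone decides which oxygen becomes O1. The forward step must favour C–H insertion over attack of the ether oxygen on the carbene and must select one of two enantiotopic benzylic hydrogens.

13 to 11 through 12: the C=N2 bond at the future C3 is cut back to a methyl ketone. Acyl-activated diazo transfer avoids diazomethane and an acid chloride. The forward step needs a kinetic enolate next to an aryl silyl ether without silyl migration, and a sulfonyl azide of low hazard.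

11 to 10: the O–Si bond is cut again, so the silyl group is put on after the cross-coupling. A free chelated phenol is tolerated in an aqueous basic coupling, whereas an aryl silyl ether ortho to a ketone would not survive it. The forward step must silylate a phenol shielded by an acyl group and a biaryl.

10 to 5 and 9: the C6–C8'' biaryl bond is cut. This is the most convergent cut, giving two halves of similar size that each derive from a cheap phloroglucinol-type starting material. The forward step is a cross-coupling that forms a tetra-ortho-substituted biaryl from an electron-rich boronate prone to protodeboronation.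

9 to 8 to 7 to 6: the C8''–B bond, the C8''–I bond and three O–benzyl bonds are cut in turn. 6 already contains the whole flavone, so nothing of it has to be built. The demand is substitution at C8'' and not at C6''.

5 to 4 to 2 to 1, with 3: the C–I bond, the O–CH2Ar bond from 3 and one O–benzyl bond are cut. The para hydroxyl of 1 is the most acidic and is not chelated, so it is alkylated first. The two ortho hydroxyls of 2 are equivalent, and once one is alkylated the other is locked by the carbonyl. That remaining phenol then directs iodine to its own ortho position, the future C6. The demands are mono-alkylation at each stage and ortho rather than para iodination.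

## Other disconnections considered

Alternative 1: The cut runs through ring A of the flavone (C8''–C8a'', C7''–C8'', C5''–C6'', C4a''–C5''). In the forward sense the diazo ketone A1 would undergo Wolff rearrangement to the ketene A2. A2 would add benzyl ethynyl ether A3 to give a cyclobutenone, which would open in a four-electron process and close in a six-electron process onto the pyranone double bond to give the phenol A4.
- In its favour: four bonds and a ring form in one operation. The hindered aryl–aryl bond needs no cross-coupling, because the phloroglucinol ring already sits on the diazo carbon; on this point it is better than the chosen plan, whose step 7 is a tetra-ortho-substituted coupling. The oxygen pattern of ring A (free 5''-OH, 7''-O-benzyl) arises without any regiochemical question, which is better than iodinating an intact flavone in step 5.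
- Against it here: the flavone it builds can be bought intact as 6. A1 needs a pyranone acid and a hindered aryl diazo unit made separately. Ethynyl ethers such as A3 are thermally labile. The 2,6-disubstituted aryl group on A2 should slow the cycloaddition.
- Comparison: on structure, it solves the half without the stereocentre and leaves ring C, ring B and C2 of the flavanone still to be built on a phloroglucinol ring. On mechanism, both plans rest on a diazo ketone and are equal in hazard class. On step economy it should be clearly longer.

Alternative 2: The cut is through the flavone pyranone (C4a''–C4'', C4''–C3'', O1''–C2''). Zerovalent palladium, formed from PdCl2(PPh3)2 under a secondary amine, would insert into the C–I bond of the iodophenol A5 and take up carbon monoxide A6. The acyl palladium would couple with the alkyne A7 to an ynone, and the phenol would close in the six-membered mode to give A8.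
- In its favour: three bonds form in one convergent step. The biaryl bond would be made earlier between two simple phloroglucinol rings, which may be easier than coupling a flavonyl boronate; on that point it is possibly better. It needs no diazo compound.
- Against it here: the iodide of A5 lies between a benzyloxy group and the hydroxyl, so oxidative addition and carbonyl insertion are slowed. Five-membered closure to an aurone competes. A6 is a toxic gas, which is no safer than the one diazo ketone of the chosen plan. The placing of iodine in A5 raises the same ortho-versus-para question as step 3, so the two plans are equal there.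
- Comparison: on structure it again rebuilds the purchasable flavone and leaves the flavanone and C2 untouched. On mechanism both use palladium for the biaryl. On step economy it should be longer.

Alternative 3: The cut removes O1–C2 and C3–C4 of ring C. A chiral phosphoric acid would dehydrate the hydroxybenzyl alcohol A9 to the ortho-quinone methide A10, which would add the styrene A11 in a hetero-Diels–Alder sense inside the chiral ion pair to give the flavan A12. A later benzylic oxidation would install the C4 ketone.
- In its favour: two bonds, ring C and C2 are made in one step, one bond more than the chosen key step. It is organocatalytic, with no diazo compound and no precious metal. All oxygens can be benzyl ethers, so one deprotection suffices; on protecting-group economy it is better. O1 is fixed by the position of the hydroxymethyl group, which equals the chosen plan.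
- Against it here: A10 has no substituent on the methide carbon, so it should be very reactive and prone to oligomerise. The well-established enantioselective versions rely on aryl- or alkynyl-substituted methides. A12 is at the wrong oxidation level, and oxidising the C4 methylene beside five benzyl ethers and the doubly activated C2–H is a serious chemoselectivity problem. A9 needs formylation and reduction on the hindered biaryl.
- Comparison: on structure it addresses the same ring and stereocentre. On mechanism its stereocontrol is less well founded for this substitution pattern. On step economy the extra hydroxymethyl and oxidation steps cancel the gain of the single deprotection.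

Key step: step 10

Assumption: the configuration of the hindered C6–C8'' axis is not defined in the target and is not controlled, so compounds 10 to 16 may exist as slowly interconverting or separable rotamers with the same C2 configuration from 14 on.

Assumption: the Rh2(PTTL)4 enantiomer is taken to be the one that delivers the (2S) product. The sense of induction at this ether C–H cannot be predicted with confidence and is not assigned in advance.

## Route

Step 1
Reactants: 1 2,4,6-trihydroxyacetophenone
Product: 2 1-[4-(benzyloxy)-2,6-dihydroxyphenyl]ethanone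
Conditions: BnBr (1.0 equiv), K2CO3 (1.1 equiv), DMF, 0 °C to rt
Reagents that add atoms: benzyl bromide, BrCc1ccccc1
Why: Williamson ether synthesis; the para hydroxyl is the most acidic and the only one not hydrogen-bonded to the acetyl group, so it should react first, and limiting the halide holds back dialkylation.

Step 2
Reactants: 2 1-[4-(benzyloxy)-2,6-dihydroxyphenyl]ethanone; 3 4-(benzyloxy)benzyl chloride
Product: 4 1-[4-(benzyloxy)-2-{[4-(benzyloxy)phenyl]methoxy}-6-hydroxyphenyl]ethanone
Conditions: K2CO3 (1.5 equiv), DMF, 50 °C
Reagents that add atoms: none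
Why: Williamson ether synthesis with a very reactive 4-alkoxybenzyl chloride; the two ortho hydroxyls of 2 are equivalent, and after one is alkylated the other is held in a strong hydrogen bond to the carbonyl and should resist a second alkylation.

Step 3
Reactants: 4 1-[4-(benzyloxy)-2-{[4-(benzyloxy)phenyl]methoxy}-6-hydroxyphenyl]ethanone
Product: 5 1-[4-(benzyloxy)-6-{[4-(benzyloxy)phenyl]methoxy}-2-hydroxy-3-iodophenyl]ethanone
Conditions: BnMe3N·ICl2 (1.05 equiv), NaHCO3, CH2Cl2–MeOH, rt
Reagents that add atoms: benzyltrimethylammonium dichloroiodate, C[N+](C)(C)Cc1ccccc1.Cl[I-]Cl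
Why: Electrophilic aromatic iodination; the free chelated phenol is the strongest activating group and should direct iodine to its open ortho position between OH and OBn, the usual outcome for 2-hydroxy-4,6-dialkoxyacetophenones. The hydrogencarbonate buffer protects the acid-labile 4-benzyloxybenzyl ether.

Step 4
Reactants: 6 apigenin
Product: 7 5,7-bis(benzyloxy)-2-[4-(benzyloxy)phenyl]chromen-4-one
Conditions: BnBr (4 equiv), K2CO3 (5 equiv), DMF, 70 °C
Reagents that add atoms: benzyl bromide, BrCc1ccccc1
Why: Exhaustive Williamson benzylation; the 7- and 4'-hydroxyls react readily, and excess halide and heat are needed to alkylate the chelated 5-hydroxyl.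

Step 5
Reactants: 7 5,7-bis(benzyloxy)-2-[4-(benzyloxy)phenyl]chromen-4-one
Product: 8 5,7-bis(benzyloxy)-2-[4-(benzyloxy)phenyl]-8-iodochromen-4-one
Conditions: I2 (1.05 equiv), AgO2CCF3 (1.05 equiv), CH2Cl2, 0 °C to rt
Reagents that add atoms: iodine, [I][I]
Why: Electrophilic aromatic iodination by the acyl hypoiodite formed from iodine and the monovalent silver salt; in 5,7-dialkoxyflavones C8 (between one alkoxy group and the ring oxygen) is expected to be more reactive and less shielded than C6 (between two benzyloxy groups). Ring B is deactivated by conjugation with the pyranone.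

Step 6
Reactants: 8 5,7-bis(benzyloxy)-2-[4-(benzyloxy)phenyl]-8-iodochromen-4-one
Product: 9 5,7-bis(benzyloxy)-2-[4-(benzyloxy)phenyl]-8-(4,4,5,5-tetramethyl-1,3,2-dioxaborolan-2-yl)chromen-4-one
Conditions: pinacolborane (1.5 equiv), Et3N (3 equiv), PdCl2(MeCN)2 (2 mol %), SPhos (8 mol %), 1,4-dioxane, 80 °C
Reagents that add atoms: pinacolborane, CC1(C)OBOC1(C)C
Why: Palladium-catalysed borylation of an aryl iodide with a dialkoxyborane (Miyaura–Masuda type); the dialkylbiarylphosphine allows di-ortho-substituted halides to react, and the anhydrous amine conditions should limit protodeboronation of the electron-rich boronate.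

Step 7
Reactants: 5 1-[4-(benzyloxy)-6-{[4-(benzyloxy)phenyl]methoxy}-2-hydroxy-3-iodophenyl]ethanone; 9 5,7-bis(benzyloxy)-2-[4-(benzyloxy)phenyl]-8-(4,4,5,5-tetramethyl-1,3,2-dioxaborolan-2-yl)chromen-4-one
Product: 10 8-[3-acetyl-6-(benzyloxy)-4-{[4-(benzyloxy)phenyl]methoxy}-2-hydroxyphenyl]-5,7-bis(benzyloxy)-2-[4-(benzyloxy)phenyl]chromen-4-one
Conditions: Pd(OAc)2 (5 mol %), SPhos (10 mol %), K3PO4 (3 equiv), toluene–H2O (10:1), 90 °C
Reagents that add atoms: none
Why: Suzuki–Miyaura coupling; zerovalent palladium carrying SPhos is one of the few catalyst systems known to form tetra-ortho-substituted biaryls. The free phenol is carried as its phenoxide and the hindered methyl ketone should be inert.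

Step 8
Reactants: 10 8-[3-acetyl-6-(benzyloxy)-4-{[4-(benzyloxy)phenyl]methoxy}-2-hydroxyphenyl]-5,7-bis(benzyloxy)-2-[4-(benzyloxy)phenyl]chromen-4-one
Product: 11 8-[3-acetyl-6-(benzyloxy)-4-{[4-(benzyloxy)phenyl]methoxy}-2-(tert-butyldimethylsilyloxy)phenyl]-5,7-bis(benzyloxy)-2-[4-(benzyloxy)phenyl]chromen-4-one
Conditions: TBSOTf (2 equiv), 2,6-lutidine (3 equiv), CH2Cl2, −40 °C to 0 °C
Reagents that add atoms: tert-butyldimethylsilyl triflate, CC(C)(C)[Si](C)(C)OS(=O)(=O)C(F)(F)F
Why: O-silylation of a phenol; the silyl triflate is reactive enough for a chelated phenol shielded by an acyl group and a biaryl, while the hindered pyridine base does not enolise the methyl ketone and buffers the acid that would cleave the 4-benzyloxybenzyl ether. Any reversible silylation of the flavone carbonyl is undone on aqueous work-up.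

Step 9
Reactants: 11 8-[3-acetyl-6-(benzyloxy)-4-{[4-(benzyloxy)phenyl]methoxy}-2-(tert-butyldimethylsilyloxy)phenyl]-5,7-bis(benzyloxy)-2-[4-(benzyloxy)phenyl]chromen-4-one
Product: 13 2-diazo-1-[4-(benzyloxy)-6-{[4-(benzyloxy)phenyl]methoxy}-2-(tert-butyldimethylsilyloxy)-3-{5,7-bis(benzyloxy)-2-[4-(benzyloxy)phenyl]-4-oxochromen-8-yl}phenyl]ethanone, via trifluoroacetyl diketone 12 (not isolated)
Conditions: LiN(SiMe3)2 (1.1 equiv), THF, −78 °C; CF3CO2CH2CF3 (1.2 equiv), −78 °C; cold dilute aq HCl quench; then 4-acetamidobenzenesulfonyl azide (1.5 equiv), Et3N (1.5 equiv), H2O (1 equiv), MeCN, rt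
Reagents that add atoms: 2,2,2-trifluoroethyl trifluoroacetate, O=C(OCC(F)(F)F)C(F)(F)F (its atoms remain only in 12); 4-acetamidobenzenesulfonyl azide, CC(=O)Nc1ccc(cc1)S(=O)(=O)N=[N+]=[N-]
Why: Detrifluoroacetylative diazo transfer (Danheiser procedure); the kinetic lithium enolate of the methyl ketone, the only acidic C–H site, is trifluoroacetylated in a Claisen condensation, and the activated diketone then takes the diazo group from the sulfonyl azide and loses the trifluoroacetyl group as an N-acylsulfonamide. The method needs no diazomethane, and the acetamido-substituted azide is among the least hazardous sulfonyl azides.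

Step 10
Reactants: 13 2-diazo-1-[4-(benzyloxy)-6-{[4-(benzyloxy)phenyl]methoxy}-2-(tert-butyldimethylsilyloxy)-3-{5,7-bis(benzyloxy)-2-[4-(benzyloxy)phenyl]-4-oxochromen-8-yl}phenyl]ethanone
Product: 14 (2S)-7-(benzyloxy)-2-[4-(benzyloxy)phenyl]-6-{5,7-bis(benzyloxy)-2-[4-(benzyloxy)phenyl]-4-oxochromen-8-yl}-5-(tert-butyldimethylsilyloxy)-2,3-dihydrochromen-4-one
Conditions: Rh2(PTTL)4 (2 mol %, enantiomer that gives (2S)-14), toluene, −20 °C to rt, slow addition of 13
Reagents that add atoms: none
Why: The divalent rhodium carboxylate attacks the diazo carbon of 13 and, after loss of dinitrogen, the electrophilic rhodium carbene at the future C3 inserts into one benzylic C–H of the neighbouring aryl 4-benzyloxybenzyl ether through a concerted, asynchronous three-centre transition state with hydride-transfer character, forming C2–C3. The closest known reaction type is the rhodium-carboxylate-catalysed cyclisation of 2-alkoxyaryl diazomethyl ketones to chroman-4-ones, including enantioselective versions with chiral carboxylates. Ring C is closed as a six-membered ring by 1,6-insertion (carbene carbon, C4, C4a, C8a, O1, C2); at the five-ring distance there is no C–H, only the oxygen itself. C2 is set by the catalyst: the chiral pocket of the four N-phthaloyl-tert-leucinate ligands decides which of the two enantiotopic benzylic hydrogens is reached, and insertion goes with retention at carbon, so the centre is under reagent control. Three selectivities are needed: insertion rather than attack of the ether oxygen on the carbene (oxonium ylide, then [1,2]-shift to a 2-benzylbenzofuran-3-one), a single site, and a single enantiotopic hydrogen. The substrate helps because the target C–H is made hydridic by both O1 and the 4-benzyloxyphenyl ring, the ether oxygen is a weakly basic aryl oxygen conjugated to the acyl-bearing ring, and the other ortho oxygen carries a silyl group with no activated C–H; the bulky carboxylate and the low temperature should further favour insertion over ylide formation. Slow addition keeps the diazo ketone dilute against carbene dimerisation, and the hindered biaryl axis is remote from the reacting atoms, so both rotamers of 13 should respond to the catalyst alike.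

Step 11
Reactants: 14 (2S)-7-(benzyloxy)-2-[4-(benzyloxy)phenyl]-6-{5,7-bis(benzyloxy)-2-[4-(benzyloxy)phenyl]-4-oxochromen-8-yl}-5-(tert-butyldimethylsilyloxy)-2,3-dihydrochromen-4-one
Product: 15 (2S)-7-(benzyloxy)-2-[4-(benzyloxy)phenyl]-6-{5,7-bis(benzyloxy)-2-[4-(benzyloxy)phenyl]-4-oxochromen-8-yl}-5-hydroxy-2,3-dihydrochromen-4-one
Conditions: Bu4NF (1.2 equiv), AcOH (1.5 equiv), THF, 0 °C
Reagents that add atoms: none
Why: Fluoride-mediated cleavage of an aryl silyl ether; the acetic acid buffer keeps free phenoxide and enolate concentrations low, so the ring opening to the chalcone that would racemise C2 should not set in. The liberated 5-hydroxyl is at once held by a hydrogen bond to the C4 carbonyl.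

Step 12
Reactants: 15 (2S)-7-(benzyloxy)-2-[4-(benzyloxy)phenyl]-6-{5,7-bis(benzyloxy)-2-[4-(benzyloxy)phenyl]-4-oxochromen-8-yl}-5-hydroxy-2,3-dihydrochromen-4-one
Product: 16 (2S)-5,7-dihydroxy-2-(4-hydroxyphenyl)-6-[5,7-dihydroxy-2-(4-hydroxyphenyl)-4-oxochromen-8-yl]-2,3-dihydrochromen-4-one
Conditions: H2 (1 atm), 10% Pd/C, THF–MeOH, rt
Reagents that add atoms: none
Why: Catalytic hydrogenolysis of five aryl benzyl ethers under neutral conditions, which do not touch C2; at ambient pressure benzyl ether cleavage should be much faster than reduction of the flavone C2''=C3'' bond, the chelated ketone or the ring benzylic C2–O1 bond. The reaction is stopped as soon as 15 and the partly debenzylated intermediates are consumed.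

## Compound list

1 | 2,4,6-trihydroxyacetophenone | CC(=O)c1c(O)cc(O)cc1O | starting material
2 | 1-[4-(benzyloxy)-2,6-dihydroxyphenyl]ethanone | CC(=O)c1c(O)cc(OCc2ccccc2)cc1O | intermediate
3 | 4-(benzyloxy)benzyl chloride | ClCc1ccc(OCc2ccccc2)cc1 | starting material
4 | 1-[4-(benzyloxy)-2-{[4-(benzyloxy)phenyl]methoxy}-6-hydroxyphenyl]ethanone | CC(=O)c1c(OCc2ccc(OCc3ccccc3)cc2)cc(OCc2ccccc2)cc1O | intermediate
5 | 1-[4-(benzyloxy)-6-{[4-(benzyloxy)phenyl]methoxy}-2-hydroxy-3-iodophenyl]ethanone | CC(=O)c1c(OCc2ccc(OCc3ccccc3)cc2)cc(OCc2ccccc2)c(I)c1O | intermediate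
6 | apigenin | O=c1cc(-c2ccc(O)cc2)oc2cc(O)cc(O)c12 | starting material
7 | 5,7-bis(benzyloxy)-2-[4-(benzyloxy)phenyl]chromen-4-one | O=c1cc(-c2ccc(OCc3ccccc3)cc2)oc2cc(OCc3ccccc3)cc(OCc3ccccc3)c12 | intermediate
8 | 5,7-bis(benzyloxy)-2-[4-(benzyloxy)phenyl]-8-iodochromen-4-one | O=c1cc(-c2ccc(OCc3ccccc3)cc2)oc2c(I)c(OCc3ccccc3)cc(OCc3ccccc3)c12 | intermediate
9 | 5,7-bis(benzyloxy)-2-[4-(benzyloxy)phenyl]-8-(4,4,5,5-tetramethyl-1,3,2-dioxaborolan-2-yl)chromen-4-one | O=c1cc(-c2ccc(OCc3ccccc3)cc2)oc2c(B3OC(C)(C)C(C)(C)O3)c(OCc3ccccc3)cc(OCc3ccccc3)c12 | intermediate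
10 | 8-[3-acetyl-6-(benzyloxy)-4-{[4-(benzyloxy)phenyl]methoxy}-2-hydroxyphenyl]-5,7-bis(benzyloxy)-2-[4-(benzyloxy)phenyl]chromen-4-one | CC(=O)c1c(OCc2ccc(OCc3ccccc3)cc2)cc(OCc2ccccc2)c(-c2c(OCc3ccccc3)cc(OCc3ccccc3)c3c(=O)cc(-c4ccc(OCc5ccccc5)cc4)oc23)c1O | intermediate
11 | 8-[3-acetyl-6-(benzyloxy)-4-{[4-(benzyloxy)phenyl]methoxy}-2-(tert-butyldimethylsilyloxy)phenyl]-5,7-bis(benzyloxy)-2-[4-(benzyloxy)phenyl]chromen-4-one | CC(=O)c1c(OCc2ccc(OCc3ccccc3)cc2)cc(OCc2ccccc2)c(-c2c(OCc3ccccc3)cc(OCc3ccccc3)c3c(=O)cc(-c4ccc(OCc5ccccc5)cc4)oc23)c1O[Si](C)(C)C(C)(C)C | intermediate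
12 | 1-[4-(benzyloxy)-6-{[4-(benzyloxy)phenyl]methoxy}-2-(tert-butyldimethylsilyloxy)-3-{5,7-bis(benzyloxy)-2-[4-(benzyloxy)phenyl]-4-oxochromen-8-yl}phenyl]-4,4,4-trifluorobutane-1,3-dione (not isolated) | O=C(CC(=O)C(F)(F)F)c1c(OCc2ccc(OCc3ccccc3)cc2)cc(OCc2ccccc2)c(-c2c(OCc3ccccc3)cc(OCc3ccccc3)c3c(=O)cc(-c4ccc(OCc5ccccc5)cc4)oc23)c1O[Si](C)(C)C(C)(C)C | intermediate
13 | 2-diazo-1-[4-(benzyloxy)-6-{[4-(benzyloxy)phenyl]methoxy}-2-(tert-butyldimethylsilyloxy)-3-{5,7-bis(benzyloxy)-2-[4-(benzyloxy)phenyl]-4-oxochromen-8-yl}phenyl]ethanone | [N-]=[N+]=CC(=O)c1c(OCc2ccc(OCc3ccccc3)cc2)cc(OCc2ccccc2)c(-c2c(OCc3ccccc3)cc(OCc3ccccc3)c3c(=O)cc(-c4ccc(OCc5ccccc5)cc4)oc23)c1O[Si](C)(C)C(C)(C)C | intermediate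
14 | (2S)-7-(benzyloxy)-2-[4-(benzyloxy)phenyl]-6-{5,7-bis(benzyloxy)-2-[4-(benzyloxy)phenyl]-4-oxochromen-8-yl}-5-(tert-butyldimethylsilyloxy)-2,3-dihydrochromen-4-one | O=C1C[C@@H](c2ccc(OCc3ccccc3)cc2)Oc2cc(OCc3ccccc3)c(-c3c(OCc4ccccc4)cc(OCc4ccccc4)c4c(=O)cc(-c5ccc(OCc6ccccc6)cc5)oc34)c(O[Si](C)(C)C(C)(C)C)c21 | intermediate
15 | (2S)-7-(benzyloxy)-2-[4-(benzyloxy)phenyl]-6-{5,7-bis(benzyloxy)-2-[4-(benzyloxy)phenyl]-4-oxochromen-8-yl}-5-hydroxy-2,3-dihydrochromen-4-one | O=C1C[C@@H](c2ccc(OCc3ccccc3)cc2)Oc2cc(OCc3ccccc3)c(-c3c(OCc4ccccc4)cc(OCc4ccccc4)c4c(=O)cc(-c5ccc(OCc6ccccc6)cc5)oc34)c(O)c21 | intermediate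
16 | (2S)-5,7-dihydroxy-2-(4-hydroxyphenyl)-6-[5,7-dihydroxy-2-(4-hydroxyphenyl)-4-oxochromen-8-yl]-2,3-dihydrochromen-4-one | O=C1C[C@@H](c2ccc(O)cc2)Oc2cc(O)c(-c3c(O)cc(O)c4c(=O)cc(-c5ccc(O)cc5)oc34)c(O)c21 | target

## Step count and least certain steps

Total: 12 steps. Longest linear sequence: 9 steps (steps 1, 2, 3, 7, 8, 9, 10, 11, 12); the branch from 6 through steps 4, 5 and 6 is equally long.

Step 10 (key step). The most likely failure is attack of the ether oxygen on the carbene followed by a [1,2]-benzyl shift, because the 4-alkoxybenzyl group migrates easily. Poor discrimination between the two benzylic hydrogens, or carbene dimerisation, are the other risks. The fallback abandons the carbene and sets the centre by conjugate addition. It sets out from 11.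
- Oxidative removal of the 4-benzyloxybenzyl group with DDQ in wet CH2Cl2 would give the silyl-protected hydroxy ketone F1.
- Condensation with dimethylformamide dimethyl acetal would give the enaminone F2.
- Mild acid (AcOH, 50 °C) would close this to the chromone F3, with the ring oxygen fixed by the only free phenol.
- Enantioselective conjugate addition of 4-(benzyloxy)phenylboronic acid to F3, catalysed by Pd(O2CCF3)2 with the appropriate enantiomer of the tert-butyl pyridine-oxazoline ligand in wet 1,2-dichloroethane, is a known base-free route to 2-arylchroman-4-ones. It would return to the route at 14.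

Step 7. Protodeboronation of the electron-rich, di-ortho-oxygenated boronate may outrun the slow transmetalation at a hindered palladium centre, and oxidative addition into the electron-rich iodophenoxide may be slow. The fallback changes the organometallic class to zinc, which is not protonated under anhydrous conditions and is well suited to tetra-ortho-substituted biaryls. It sets out from 5 and 8.
- 5 would be silylated (TBSOTf, 2,6-lutidine) to the iodo silyl ether F4.
- 8 would be converted by zinc dust and LiCl in THF into the arylzinc iodide F5.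
- Negishi coupling of F4 and F5 with Pd(OAc)2 and SPhos in THF at 60 °C would return to the route at 11.

Step 9. The silyl group may migrate from the aryl oxygen to the enolate oxygen through a six-membered transition state, or be lost under the basic conditions, before the enolate is acylated. The fallback avoids any strong base. It sets out from 10.
- Heating with dimethylformamide dimethyl acetal would give the hydroxy enaminone F6.
- Silylation with TBSCl and imidazole in DMF would give the silyl enaminone F7.
- Diazo transfer from 4-acetamidobenzenesulfonyl azide to the enaminone double bond (cycloaddition, then loss of an N-sulfonylformamidine) is a known neutral route to diazomethyl ketones. It would return to the route at 13.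

Step 5. Iodination may occur at C6'' instead of, or as well as, C8'', or twice. The fallback builds the iodoflavone from an acetophenone in which the iodine position is fixed before the pyranone exists. It sets out from 1.
- Dibenzylation (BnBr, K2CO3, DMF) would give the mono-phenol F8.
- Iodination ortho to the chelated phenol, as in step 3, would give the iodo ketone F9.
- Claisen–Schmidt condensation with 4-(benzyloxy)benzaldehyde (KOH, EtOH) would give the chalcone F10.
- Oxidative cyclisation with catalytic iodine in DMSO at 120 °C would close the flavone through the phenol next to the iodine. It would return to the route at 8.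

Step 3. Iodination may go para to the phenol (between the two ether oxygens) instead of ortho, or the acid released may cleave the 4-benzyloxybenzyl ether. The fallback changes the order so that symmetry removes the regiochemical question. It sets out from 2.
- Iodination of the symmetrical 2 with the same reagent can give only one mono-iodide, F11.
- Alkylation with 3 (K2CO3, DMF) should then occur at the hydroxyl remote from the iodine, the other being flanked by both iodine and the acyl group. It would return to the route at 5.

## Further compounds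

F1 | step 10 | 8-[3-acetyl-6-(benzyloxy)-2-(tert-butyldimethylsilyloxy)-4-hydroxyphenyl]-5,7-bis(benzyloxy)-2-[4-(benzyloxy)phenyl]chromen-4-one | CC(=O)c1c(O)cc(OCc2ccccc2)c(-c2c(OCc3ccccc3)cc(OCc3ccccc3)c3c(=O)cc(-c4ccc(OCc5ccccc5)cc4)oc23)c1O[Si](C)(C)C(C)(C)C
F2 | step 10 | (E)-1-[4-(benzyloxy)-2-(tert-butyldimethylsilyloxy)-6-hydroxy-3-{5,7-bis(benzyloxy)-2-[4-(benzyloxy)phenyl]-4-oxochromen-8-yl}phenyl]-3-(dimethylamino)prop-2-en-1-one | CN(C)/C=C/C(=O)c1c(O)cc(OCc2ccccc2)c(-c2c(OCc3ccccc3)cc(OCc3ccccc3)c3c(=O)cc(-c4ccc(OCc5ccccc5)cc4)oc23)c1O[Si](C)(C)C(C)(C)C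
F3 | step 10 | 7-(benzyloxy)-6-{5,7-bis(benzyloxy)-2-[4-(benzyloxy)phenyl]-4-oxochromen-8-yl}-5-(tert-butyldimethylsilyloxy)chromen-4-one | O=c1ccoc2cc(OCc3ccccc3)c(-c3c(OCc4ccccc4)cc(OCc4ccccc4)c4c(=O)cc(-c5ccc(OCc6ccccc6)cc5)oc34)c(O[Si](C)(C)C(C)(C)C)c12
F4 | step 7 | 1-[4-(benzyloxy)-6-{[4-(benzyloxy)phenyl]methoxy}-2-(tert-butyldimethylsilyloxy)-3-iodophenyl]ethanone | CC(=O)c1c(OCc2ccc(OCc3ccccc3)cc2)cc(OCc2ccccc2)c(I)c1O[Si](C)(C)C(C)(C)C
F5 | step 7 | {5,7-bis(benzyloxy)-2-[4-(benzyloxy)phenyl]-4-oxochromen-8-yl}zinc iodide | O=c1cc(-c2ccc(OCc3ccccc3)cc2)oc2c([Zn]I)c(OCc3ccccc3)cc(OCc3ccccc3)c12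
F6 | step 9 | (E)-1-[4-(benzyloxy)-6-{[4-(benzyloxy)phenyl]methoxy}-2-hydroxy-3-{5,7-bis(benzyloxy)-2-[4-(benzyloxy)phenyl]-4-oxochromen-8-yl}phenyl]-3-(dimethylamino)prop-2-en-1-one | CN(C)/C=C/C(=O)c1c(OCc2ccc(OCc3ccccc3)cc2)cc(OCc2ccccc2)c(-c2c(OCc3ccccc3)cc(OCc3ccccc3)c3c(=O)cc(-c4ccc(OCc5ccccc5)cc4)oc23)c1O
F7 | step 9 | (E)-1-[4-(benzyloxy)-6-{[4-(benzyloxy)phenyl]methoxy}-2-(tert-butyldimethylsilyloxy)-3-{5,7-bis(benzyloxy)-2-[4-(benzyloxy)phenyl]-4-oxochromen-8-yl}phenyl]-3-(dimethylamino)prop-2-en-1-one | CN(C)/C=C/C(=O)c1c(OCc2ccc(OCc3ccccc3)cc2)cc(OCc2ccccc2)c(-c2c(OCc3ccccc3)cc(OCc3ccccc3)c3c(=O)cc(-c4ccc(OCc5ccccc5)cc4)oc23)c1O[Si](C)(C)C(C)(C)C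
F8 | step 5 | 1-[2,4-bis(benzyloxy)-6-hydroxyphenyl]ethanone | CC(=O)c1c(O)cc(OCc2ccccc2)cc1OCc1ccccc1
F9 | step 5 | 1-[4,6-bis(benzyloxy)-2-hydroxy-3-iodophenyl]ethanone | CC(=O)c1c(O)c(I)c(OCc2ccccc2)cc1OCc1ccccc1
F10 | step 5 | (E)-1-[4,6-bis(benzyloxy)-2-hydroxy-3-iodophenyl]-3-[4-(benzyloxy)phenyl]prop-2-en-1-one | O=C(/C=C/c1ccc(OCc2ccccc2)cc1)c1c(O)c(I)c(OCc2ccccc2)cc1OCc1ccccc1
F11 | step 3 | 1-[4-(benzyloxy)-2,6-dihydroxy-3-iodophenyl]ethanone | CC(=O)c1c(O)cc(OCc2ccccc2)c(I)c1O
A1 | alternative 1 | 2-diazo-2-[2,6-bis(benzyloxy)-4-(methoxymethoxy)phenyl]-1-[6-(4-benzyloxyphenyl)-4-oxo-4H-pyran-2-yl]ethanone | [N-]=[N+]=C(C(=O)c1cc(=O)cc(-c2ccc(OCc3ccccc3)cc2)o1)c1c(OCc2ccccc2)cc(OCOC)cc1OCc1ccccc1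
A2 | alternative 1 | 2-[2,6-bis(benzyloxy)-4-(methoxymethoxy)phenyl]-2-[6-(4-benzyloxyphenyl)-4-oxo-4H-pyran-2-yl]ethenone | O=C=C(c1cc(=O)cc(-c2ccc(OCc3ccccc3)cc2)o1)c1c(OCc2ccccc2)cc(OCOC)cc1OCc1ccccc1
A3 | alternative 1 | benzyl ethynyl ether | C#COCc1ccccc1
A4 | alternative 1 | 7-benzyloxy-8-[2,6-bis(benzyloxy)-4-(methoxymethoxy)phenyl]-2-(4-benzyloxyphenyl)-5-hydroxychromen-4-one | O=c1cc(-c2ccc(OCc3ccccc3)cc2)oc2c(-c3c(OCc4ccccc4)cc(OCOC)cc3OCc3ccccc3)c(OCc3ccccc3)cc(O)c12
A5 | alternative 2 | 3,5-bis(benzyloxy)-2-iodo-6-[2,6-bis(benzyloxy)-4-(triisopropylsilyloxy)phenyl]phenol | Oc1c(I)c(OCc2ccccc2)cc(OCc2ccccc2)c1-c1c(OCc2ccccc2)cc(O[Si](C(C)C)(C(C)C)C(C)C)cc1OCc1ccccc1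
A6 | alternative 2 | carbon monoxide | [C-]#[O+]
A7 | alternative 2 | 4-benzyloxyphenylacetylene | C#Cc1ccc(OCc2ccccc2)cc1
A8 | alternative 2 | 5,7-bis(benzyloxy)-2-(4-benzyloxyphenyl)-8-[2,6-bis(benzyloxy)-4-(triisopropylsilyloxy)phenyl]chromen-4-one | O=c1cc(-c2ccc(OCc3ccccc3)cc2)oc2c(-c3c(OCc4ccccc4)cc(O[Si](C(C)C)(C(C)C)C(C)C)cc3OCc3ccccc3)c(OCc3ccccc3)cc(OCc3ccccc3)c12
A9 | alternative 3 | 5,7-bis(benzyloxy)-2-(4-benzyloxyphenyl)-8-[2,6-bis(benzyloxy)-4-hydroxy-3-(hydroxymethyl)phenyl]chromen-4-one | OCc1c(O)cc(OCc2ccccc2)c(-c2c(OCc3ccccc3)cc(OCc3ccccc3)c3c(=O)cc(-c4ccc(OCc5ccccc5)cc4)oc23)c1OCc1ccccc1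
A10 | alternative 3 | 3,5-bis(benzyloxy)-4-{5,7-bis(benzyloxy)-2-(4-benzyloxyphenyl)-4-oxochromen-8-yl}-6-methylidenecyclohexa-2,4-dien-1-one | C=C1C(=O)C=C(OCc2ccccc2)C(-c2c(OCc3ccccc3)cc(OCc3ccccc3)c3c(=O)cc(-c4ccc(OCc5ccccc5)cc4)oc23)=C1OCc1ccccc1
A11 | alternative 3 | 4-benzyloxystyrene | C=Cc1ccc(OCc2ccccc2)cc1
A12 | alternative 3 | (2S)-5,7-bis(benzyloxy)-2-(4-benzyloxyphenyl)-6-{5,7-bis(benzyloxy)-2-(4-benzyloxyphenyl)-4-oxochromen-8-yl}chroman | C1C[C@@H](c2ccc(OCc3ccccc3)cc2)Oc2cc(OCc3ccccc3)c(-c3c(OCc4ccccc4)cc(OCc4ccccc4)c4c(=O)cc(-c5ccc(OCc6ccccc6)cc5)oc34)c(OCc3ccccc3)c21
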